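**Retrosynthetic overview**

- Feature: the target is a 2,2-dimethyl-2H-chromene (O1, C2–C4, C4a, C5–C8, C8a) whose two alkenes, C3=C4 in the pyran ring (ring C) and C2''=C3'' in the C6 prenyl chain, both hang from ring A at the meta-related carbons C4a and C6; C4a also lies between the two ring A oxygens (O1 on C8a and the C5 hydroxyl).
- Last disconnection: the two aryl silyl ethers (C5–O on ring A, C4'–O on ring B), cleaved by fluoride.
- Key disconnection: C3=C4 by ring-closing metathesis of a C4a vinyl group with an O1-bound 1,1-dimethylallyl group, and C2''=C3'' by cross metathesis of a C6 allyl group with 2-methylbut-2-ene, in one flask, back to triene 19.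
- Triene 19 from dihydroresveratrol: the C4a carbon by directed lithiation and formylation between the ring A oxygens, the C6 allyl by O-allylation and Claisen rearrangement, the O1 ether by tertiary propargylation and semi-hydrogenation, the vinyl group by Wittig methylenation.
- Ring order: rings A and B come with dihydroresveratrol; ring C is the only ring formed, in step 11.

Key step: step 11

Assumptions (remarks on the chemistry):
- The target has no stereocentre, so none has to be set.
- Ring B is carried as a triisopropylsilyl ether and the C5 oxygen as a tert-butyldimethylsilyl ether, so that the ring B ether survives the Claisen step and the amine-base steps.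
- Direct electrophilic formylation of a 5-alkylresorcinol goes next to the alkyl chain, so the formyl group is introduced by lithiation of the tris(methoxymethyl) ether.
- Aryl 1,1-dimethylallyl ethers undergo Claisen rearrangement on heating, so every step after the semi-hydrogenation is kept at or below 40 °C.

**Route**

Step 1
Reactants: 1 dihydroresveratrol
Product: 2 1,3-bis(methoxymethoxy)-5-{2-[4-(methoxymethoxy)phenyl]ethyl}benzene
Conditions: NaH, MOMCl, DMF, 0 °C to rt
Reagents that add atoms: chloromethyl methyl ether (MOMCl), COCCl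
Why: Williamson O-alkylation of the three sodium phenoxides with the reactive chloromethyl ether protects every hydroxyl as a methoxymethyl ether, the group that later directs lithiation to the carbon between the two ring A oxygens.

Step 2
Reactants: 2 1,3-bis(methoxymethoxy)-5-{2-[4-(methoxymethoxy)phenyl]ethyl}benzene
Product: 5 2,6-bis(methoxymethoxy)-4-{2-[4-(methoxymethoxy)phenyl]ethyl}benzaldehyde, via aryllithium 3 (not isolated), via lithium hemiaminal alkoxide 4 (not isolated)
Conditions: n-BuLi (1.1 equiv), TMEDA, THF, 0 °C; DMF, 0 °C to rt; H2O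
Reagents that add atoms: N,N-dimethylformamide, CN(C)C=O; n-butyllithium, CCCC[Li] (lithium of 3 and 4 only)
Why: Directed ortho-metalation takes place at the ring A carbon flanked by two methoxymethoxy groups, where both ethers bind lithium and acidify the same C–H bond more than the single ether on ring B can, and formylation of the aryllithium with DMF followed by hydrolysis of the hemiaminal alkoxide gives the aldehyde.

Step 3
Reactants: 5 2,6-bis(methoxymethoxy)-4-{2-[4-(methoxymethoxy)phenyl]ethyl}benzaldehyde
Product: 6 2,6-dihydroxy-4-[2-(4-hydroxyphenyl)ethyl]benzaldehyde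
Conditions: 3 M HCl, MeOH, 50 °C
Reagents that add atoms: none
Why: Acid-catalysed acetal exchange with methanol removes all three methoxymethyl groups as dimethoxymethane, and the formyl group deactivates ring A against recombination with the oxocarbenium ion.

Step 4
Reactants: 6 2,6-dihydroxy-4-[2-(4-hydroxyphenyl)ethyl]benzaldehyde; 7 allyl bromide
Product: 8 2-(allyloxy)-6-hydroxy-4-[2-(4-hydroxyphenyl)ethyl]benzaldehyde
Conditions: allyl bromide (1.05 equiv), KHCO3 (1.1 equiv), DMF, 40 °C
Reagents that add atoms: allyl bromide 7, C=CCBr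
Why: Williamson ether synthesis under a weak base occurs at a ring A hydroxyl because only a phenol ortho to the formyl group is acidic enough to be ionised by bicarbonate, and after one alkylation the last ring A hydroxyl is locked in a hydrogen bond to the carbonyl and reacts far more slowly; the two ring A hydroxyls are equivalent, so no regiochemical question arises.

Step 5
Reactants: 8 2-(allyloxy)-6-hydroxy-4-[2-(4-hydroxyphenyl)ethyl]benzaldehyde
Product: 9 2-(allyloxy)-6-hydroxy-4-{2-[4-(triisopropylsilyloxy)phenyl]ethyl}benzaldehyde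
Conditions: TIPSCl (1.2 equiv), imidazole, DMF, 0 °C to rt
Reagents that add atoms: chlorotriisopropylsilane (TIPSCl), CC(C)[Si](Cl)(C(C)C)C(C)C
Why: Imidazole-promoted O-silylation goes to the free, unhindered ring B phenol and leaves the ring A hydroxyl, which is hydrogen-bonded to the aldehyde, untouched.

Step 6
Reactants: 9 2-(allyloxy)-6-hydroxy-4-{2-[4-(triisopropylsilyloxy)phenyl]ethyl}benzaldehyde
Product: 11 3-allyl-2,6-dihydroxy-4-{2-[4-(triisopropylsilyloxy)phenyl]ethyl}benzaldehyde, via Claisen ortho-dienone 10 (not isolated)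
Conditions: N,N-diethylaniline, 190 °C, sealed tube, argon
Reagents that add atoms: none
Why: Aromatic Claisen rearrangement, a [3,3]-sigmatropic shift through a chair transition state, moves the allyl group to the free ortho carbon next to the arylethyl chain, the other ortho carbon being blocked by the formyl group, and tautomerisation of the dienone restores the aromatic ring.

Step 7
Reactants: 11 3-allyl-2,6-dihydroxy-4-{2-[4-(triisopropylsilyloxy)phenyl]ethyl}benzaldehyde; 12 2-methylbut-3-yn-2-ol
Product: 14 3-allyl-2-hydroxy-6-[(2-methylbut-3-yn-2-yl)oxy]-4-{2-[4-(triisopropylsilyloxy)phenyl]ethyl}benzaldehyde, via 2-methylbut-3-yn-2-yl trifluoroacetate 13 (not isolated)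
Conditions: 12, (CF3CO)2O, DBU, MeCN, −5 °C; then 11, DBU, CuCl2·2H2O (1 mol %), MeCN, −5 to 0 °C
Reagents that add atoms: 2-methylbut-3-yn-2-ol 12, CC(C)(O)C#C; trifluoroacetic anhydride, O=C(OC(=O)C(F)(F)F)C(F)(F)F (trifluoroacetyl group of 13 only)
Why: Copper-catalysed propargylic substitution of a tertiary propargylic ester by a phenoxide is the standard way to aryl 1,1-dimethylpropargyl ethers, and the bulky electrophile should be taken up by the hydroxyl that has a hydrogen atom on its far side, not by the one wedged between the allyl and formyl groups.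

Step 8
Reactants: 14 3-allyl-2-hydroxy-6-[(2-methylbut-3-yn-2-yl)oxy]-4-{2-[4-(triisopropylsilyloxy)phenyl]ethyl}benzaldehyde
Product: 15 3-allyl-2-(tert-butyldimethylsilyloxy)-6-[(2-methylbut-3-yn-2-yl)oxy]-4-{2-[4-(triisopropylsilyloxy)phenyl]ethyl}benzaldehyde
Conditions: TBSCl (2 equiv), imidazole, DMAP (cat.), DMF, rt to 40 °C
Reagents that add atoms: tert-butyldimethylsilyl chloride (TBSCl), CC(C)(C)[Si](C)(C)Cl
Why: O-silylation of the last phenol, which is hindered and hydrogen-bonded, is forced with excess silyl chloride and nucleophilic catalysis by DMAP, and it is done at the propargyl ether stage because that ether tolerates gentle warming.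

Step 9
Reactants: 15 3-allyl-2-(tert-butyldimethylsilyloxy)-6-[(2-methylbut-3-yn-2-yl)oxy]-4-{2-[4-(triisopropylsilyloxy)phenyl]ethyl}benzaldehyde
Product: 16 3-allyl-2-(tert-butyldimethylsilyloxy)-6-[(2-methylbut-3-en-2-yl)oxy]-4-{2-[4-(triisopropylsilyloxy)phenyl]ethyl}benzaldehyde
Conditions: H2 (1 atm, 1 equiv taken up), Pd/CaCO3 poisoned with Pb(OAc)2 (Lindlar catalyst), quinoline, EtOAc, rt
Reagents that add atoms: none
Why: Lindlar semi-hydrogenation adds one equivalent of hydrogen to the terminal alkyne, which binds the lead-poisoned palladium surface much more strongly than the allyl alkene or the aldehyde, so reduction should stop at the 1,1-dimethylallyl ether.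

Step 10
Reactants: 16 3-allyl-2-(tert-butyldimethylsilyloxy)-6-[(2-methylbut-3-en-2-yl)oxy]-4-{2-[4-(triisopropylsilyloxy)phenyl]ethyl}benzaldehyde; 17 methyltriphenylphosphonium bromide
Product: 19 2-allyl-1-(tert-butyldimethylsilyloxy)-5-[(2-methylbut-3-en-2-yl)oxy]-3-{2-[4-(triisopropylsilyloxy)phenyl]ethyl}-6-vinylbenzene, via methylenetriphenylphosphorane 18 (not isolated)
Conditions: 17 (1.6 equiv), KOtBu (1.5 equiv), THF, 0 °C; then 16, 0 °C to rt
Reagents that add atoms: methyltriphenylphosphonium bromide 17, C[P+](c1ccccc1)(c1ccccc1)c1ccccc1.[Br-]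
Why: Wittig methylenation with the lithium-free ylide turns the doubly ortho-substituted aldehyde into the styrene by cycloaddition and cycloreversion, without a long-lived alkoxide that could pull the neighbouring silyl group over, and at a temperature at which the tertiary allyl ether does not undergo Claisen rearrangement.

Step 11
Reactants: 19 2-allyl-1-(tert-butyldimethylsilyloxy)-5-[(2-methylbut-3-en-2-yl)oxy]-3-{2-[4-(triisopropylsilyloxy)phenyl]ethyl}-6-vinylbenzene; 20 2-methylbut-2-ene
Product: 22 5-(tert-butyldimethylsilyloxy)-2,2-dimethyl-6-(3-methylbut-2-en-1-yl)-7-{2-[4-(triisopropylsilyloxy)phenyl]ethyl}-2H-chromene, via 6-allylchromene silyl ether 21 (not isolated)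
Conditions: second-generation Grubbs catalyst (H2IMes)(PCy3)Cl2Ru=CHPh (5 mol %), 1,4-benzoquinone (10 mol %), CH2Cl2 (0.01 M), 40 °C; then 2-methylbut-2-ene (large excess), (H2IMes)(PCy3)Cl2Ru=CHPh (3 mol %), 40 °C, sealed vessel
Reagents that add atoms: 2-methylbut-2-ene 20, CC=C(C)C
Why: The ruthenium alkylidene exchanges onto a terminal alkene of 19, and the carbene, held near the second alkene by the C4a–C8a–O1 connection, passes through a ruthenacyclobutane that collapses to the C3=C4 bond and ethylene; the ruthenium methylidene then enters the cross-metathesis cycle, in which the C6 allyl group and 2-methylbut-2-ene exchange alkylidene halves to give the C2''=C3'' prenyl alkene and propene. Both halves are known reaction types, ring-closing metathesis of ortho-vinylaryl allyl ethers to 2H-chromenes and conversion of allylarenes into prenylarenes by cross metathesis with 2-methylbut-2-ene. Ring C closes as a six-membered ring by joining the terminal-alkene carbons of the C4a vinyl group and of the O1-bound 1,1-dimethylallyl group, and the gem-dimethyl group at C2 presses the reacting ends together. No stereocentre is formed, and the cis geometry of C3=C4 is fixed by the ring. The step needs ring closure to come before any cross metathesis of the styrene, which is secured by adding 2-methylbut-2-ene only after ethylene evolution has ceased and by high dilution, which also holds back dimerisation through the allyl group; the allyl group cannot reach either ring-closing partner because it sits meta to C4a and para to C8a. The trisubstituted prenyl alkene and the cyclic chromene alkene react too slowly to re-enter the cycle, and 1,4-benzoquinone suppresses migration of the allyl double bond by ruthenium hydrides.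

Step 12
Reactants: 22 5-(tert-butyldimethylsilyloxy)-2,2-dimethyl-6-(3-methylbut-2-en-1-yl)-7-{2-[4-(triisopropylsilyloxy)phenyl]ethyl}-2H-chromene
Product: 23 7-[2-(4-hydroxyphenyl)ethyl]-2,2-dimethyl-6-(3-methylbut-2-en-1-yl)-2H-chromen-5-ol (CNP0243348.0)
Conditions: TBAF (2.5 equiv), AcOH (2.5 equiv), THF, 0 °C to rt
Reagents that add atoms: none
Why: Fluoride attacks silicon to give pentacoordinate silicates that release both phenols (desilylation), and acetic acid buffering keeps the acid- and oxidation-sensitive chromenol from sitting as a basic phenoxide.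

**Compound list**

1 | dihydroresveratrol, 5-[2-(4-hydroxyphenyl)ethyl]benzene-1,3-diol | Oc1ccc(CCc2cc(O)cc(O)c2)cc1 | starting material
2 | 1,3-bis(methoxymethoxy)-5-{2-[4-(methoxymethoxy)phenyl]ethyl}benzene | COCOc1ccc(CCc2cc(OCOC)cc(OCOC)c2)cc1 | intermediate
3 | 2,6-bis(methoxymethoxy)-4-{2-[4-(methoxymethoxy)phenyl]ethyl}phenyllithium (aryllithium, formed in the flask) | [Li]c1c(OCOC)cc(CCc2ccc(OCOC)cc2)cc1OCOC | intermediate
4 | lithium (dimethylamino){2,6-bis(methoxymethoxy)-4-[2-(4-(methoxymethoxy)phenyl)ethyl]phenyl}methanolate (racemic hemiaminal alkoxide, formed in the flask) | [Li]OC(N(C)C)c1c(OCOC)cc(CCc2ccc(OCOC)cc2)cc1OCOC | intermediate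
5 | 2,6-bis(methoxymethoxy)-4-{2-[4-(methoxymethoxy)phenyl]ethyl}benzaldehyde | O=Cc1c(OCOC)cc(CCc2ccc(OCOC)cc2)cc1OCOC | intermediate
6 | 2,6-dihydroxy-4-[2-(4-hydroxyphenyl)ethyl]benzaldehyde | O=Cc1c(O)cc(CCc2ccc(O)cc2)cc1O | intermediate
7 | allyl bromide | C=CCBr | starting material
8 | 2-(allyloxy)-6-hydroxy-4-[2-(4-hydroxyphenyl)ethyl]benzaldehyde | C=CCOc1cc(CCc2ccc(O)cc2)cc(O)c1C=O | intermediate
9 | 2-(allyloxy)-6-hydroxy-4-{2-[4-(triisopropylsilyloxy)phenyl]ethyl}benzaldehyde | C=CCOc1cc(CCc2ccc(O[Si](C(C)C)(C(C)C)C(C)C)cc2)cc(O)c1C=O | intermediate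
10 | 6-allyl-2-formyl-3-hydroxy-5-{2-[4-(triisopropylsilyloxy)phenyl]ethyl}cyclohexa-2,4-dien-1-one (racemic Claisen ortho-dienone, formed in the flask) | C=CCC1C(CCc2ccc(O[Si](C(C)C)(C(C)C)C(C)C)cc2)=CC(O)=C(C=O)C1=O | intermediate
11 | 3-allyl-2,6-dihydroxy-4-{2-[4-(triisopropylsilyloxy)phenyl]ethyl}benzaldehyde | C=CCc1c(CCc2ccc(O[Si](C(C)C)(C(C)C)C(C)C)cc2)cc(O)c(C=O)c1O | intermediate
12 | 2-methylbut-3-yn-2-ol | CC(C)(O)C#C | starting material
13 | 2-methylbut-3-yn-2-yl trifluoroacetate (formed in the flask) | CC(C)(OC(=O)C(F)(F)F)C#C | intermediate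
14 | 3-allyl-2-hydroxy-6-[(2-methylbut-3-yn-2-yl)oxy]-4-{2-[4-(triisopropylsilyloxy)phenyl]ethyl}benzaldehyde | C=CCc1c(CCc2ccc(O[Si](C(C)C)(C(C)C)C(C)C)cc2)cc(OC(C)(C)C#C)c(C=O)c1O | intermediate
15 | 3-allyl-2-(tert-butyldimethylsilyloxy)-6-[(2-methylbut-3-yn-2-yl)oxy]-4-{2-[4-(triisopropylsilyloxy)phenyl]ethyl}benzaldehyde | C=CCc1c(CCc2ccc(O[Si](C(C)C)(C(C)C)C(C)C)cc2)cc(OC(C)(C)C#C)c(C=O)c1O[Si](C)(C)C(C)(C)C | intermediate
16 | 3-allyl-2-(tert-butyldimethylsilyloxy)-6-[(2-methylbut-3-en-2-yl)oxy]-4-{2-[4-(triisopropylsilyloxy)phenyl]ethyl}benzaldehyde | C=CCc1c(CCc2ccc(O[Si](C(C)C)(C(C)C)C(C)C)cc2)cc(OC(C)(C)C=C)c(C=O)c1O[Si](C)(C)C(C)(C)C | intermediate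
17 | methyltriphenylphosphonium bromide | C[P+](c1ccccc1)(c1ccccc1)c1ccccc1.[Br-] | starting material
18 | methylenetriphenylphosphorane (formed in the flask) | C=P(c1ccccc1)(c1ccccc1)c1ccccc1 | intermediate
19 | 2-allyl-1-(tert-butyldimethylsilyloxy)-5-[(2-methylbut-3-en-2-yl)oxy]-3-{2-[4-(triisopropylsilyloxy)phenyl]ethyl}-6-vinylbenzene (key-step precursor) | C=CCc1c(CCc2ccc(O[Si](C(C)C)(C(C)C)C(C)C)cc2)cc(OC(C)(C)C=C)c(C=C)c1O[Si](C)(C)C(C)(C)C | intermediate
20 | 2-methylbut-2-ene | CC=C(C)C | starting material
21 | 6-allyl-5-(tert-butyldimethylsilyloxy)-2,2-dimethyl-7-{2-[4-(triisopropylsilyloxy)phenyl]ethyl}-2H-chromene (formed in the flask) | C=CCc1c(CCc2ccc(O[Si](C(C)C)(C(C)C)C(C)C)cc2)cc2c(c1O[Si](C)(C)C(C)(C)C)C=CC(C)(C)O2 | intermediate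
22 | 5-(tert-butyldimethylsilyloxy)-2,2-dimethyl-6-(3-methylbut-2-en-1-yl)-7-{2-[4-(triisopropylsilyloxy)phenyl]ethyl}-2H-chromene (key-step product) | CC(C)=CCc1c(CCc2ccc(O[Si](C(C)C)(C(C)C)C(C)C)cc2)cc2c(c1O[Si](C)(C)C(C)(C)C)C=CC(C)(C)O2 | intermediate
23 | 7-[2-(4-hydroxyphenyl)ethyl]-2,2-dimethyl-6-(3-methylbut-2-en-1-yl)-2H-chromen-5-ol (CNP0243348.0) | CC(C)=CCc1c(CCc2ccc(O)cc2)cc2c(c1O)C=CC(C)(C)O2 | target

**Count**

Total steps: 12. Longest linear sequence: 12 steps (1 to 23).

**Steps most likely to fail, with fallbacks**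

Step 11. Ruthenium may load first on the unhindered allyl group and couple two molecules through it. Loading on the doubly ortho-flanked styrene may be slow. Ethylidene may be transferred from 2-methylbut-2-ene in place of isopropylidene, or the allyl double bond may migrate into conjugation before cross metathesis. The fallback separates the two metatheses and moves the cross metathesis ahead of the Wittig reaction. It sets out from aldehyde 16, which has no styrene yet. Cross metathesis of 16 with 2-methylbut-2-ene (20) and (H2IMes)(PCy3)Cl2Ru=CHPh in CH2Cl2 at 40 °C should give 2-(tert-butyldimethylsilyloxy)-6-[(2-methylbut-3-en-2-yl)oxy]-3-(3-methylbut-2-en-1-yl)-4-{2-[4-(triisopropylsilyloxy)phenyl]ethyl}benzaldehyde F1; the hindered 1,1-dimethylallyl alkene should stay out of this reaction. Wittig methylenation under the conditions of step 10 should then give 1-(tert-butyldimethylsilyloxy)-5-[(2-methylbut-3-en-2-yl)oxy]-2-(3-methylbut-2-en-1-yl)-3-{2-[4-(triisopropylsilyloxy)phenyl]ethyl}-6-vinylbenzene F2. Ring-closing metathesis of F2 alone with the same catalyst at high dilution, with only two terminal alkenes left in the molecule, should give 22, where the fallback rejoins the route.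

Step 7. Site selectivity between the two ring A hydroxyls may be lost, with etherification at the hindered hydroxyl or at both. The fallback fixes the site by protection before the Claisen rearrangement and sets out from 9. Acetylation of the free hydroxyl (Ac2O, pyridine, DMAP) should give 2-acetoxy-6-(allyloxy)-4-{2-[4-(triisopropylsilyloxy)phenyl]ethyl}benzaldehyde F3. Claisen rearrangement as in step 6 should give 6-acetoxy-3-allyl-2-hydroxy-4-{2-[4-(triisopropylsilyloxy)phenyl]ethyl}benzaldehyde F4, in which only the hydroxyl destined for silicon is free. Silylation as in step 8 should give 6-acetoxy-3-allyl-2-(tert-butyldimethylsilyloxy)-4-{2-[4-(triisopropylsilyloxy)phenyl]ethyl}benzaldehyde F5. Brief methanolysis of the activated aryl acetate (K2CO3, MeOH, 0 °C) should give 3-allyl-2-(tert-butyldimethylsilyloxy)-6-hydroxy-4-{2-[4-(triisopropylsilyloxy)phenyl]ethyl}benzaldehyde F6. Copper-catalysed etherification of this single free phenol with trifluoroacetate 13 under the conditions of step 7 should give 15, where the fallback rejoins the route.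

Step 4. Chemoselectivity may be lost, with allylation of the ring B phenol or of both ring A hydroxyls. The fallback protects ring B before the allylation and sets out from 6. Exhaustive silylation (TIPSCl in excess, imidazole, DMF) should give 2,6-bis(triisopropylsilyloxy)-4-{2-[4-(triisopropylsilyloxy)phenyl]ethyl}benzaldehyde F7. The two silyl ethers ortho to the formyl group are far more labile to base than the ring B ether, so K2CO3 in MeOH at 0 °C should give 2,6-dihydroxy-4-{2-[4-(triisopropylsilyloxy)phenyl]ethyl}benzaldehyde F8. Mono-allylation of F8 (allyl bromide 1.0 equiv, K2CO3 1.0 equiv, acetone), in which the second hydroxyl is held back by its hydrogen bond to the carbonyl, should give 9, where the fallback rejoins the route.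

**Further compounds**

F1 | step 11 | 2-(tert-butyldimethylsilyloxy)-6-[(2-methylbut-3-en-2-yl)oxy]-3-(3-methylbut-2-en-1-yl)-4-{2-[4-(triisopropylsilyloxy)phenyl]ethyl}benzaldehyde | CC(C)=CCc1c(CCc2ccc(O[Si](C(C)C)(C(C)C)C(C)C)cc2)cc(OC(C)(C)C=C)c(C=O)c1O[Si](C)(C)C(C)(C)C
F2 | step 11 | 1-(tert-butyldimethylsilyloxy)-5-[(2-methylbut-3-en-2-yl)oxy]-2-(3-methylbut-2-en-1-yl)-3-{2-[4-(triisopropylsilyloxy)phenyl]ethyl}-6-vinylbenzene | CC(C)=CCc1c(CCc2ccc(O[Si](C(C)C)(C(C)C)C(C)C)cc2)cc(OC(C)(C)C=C)c(C=C)c1O[Si](C)(C)C(C)(C)C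
F3 | step 7 | 2-acetoxy-6-(allyloxy)-4-{2-[4-(triisopropylsilyloxy)phenyl]ethyl}benzaldehyde | C=CCOc1cc(CCc2ccc(O[Si](C(C)C)(C(C)C)C(C)C)cc2)cc(OC(C)=O)c1C=O
F4 | step 7 | 6-acetoxy-3-allyl-2-hydroxy-4-{2-[4-(triisopropylsilyloxy)phenyl]ethyl}benzaldehyde | C=CCc1c(CCc2ccc(O[Si](C(C)C)(C(C)C)C(C)C)cc2)cc(OC(C)=O)c(C=O)c1O
F5 | step 7 | 6-acetoxy-3-allyl-2-(tert-butyldimethylsilyloxy)-4-{2-[4-(triisopropylsilyloxy)phenyl]ethyl}benzaldehyde | C=CCc1c(CCc2ccc(O[Si](C(C)C)(C(C)C)C(C)C)cc2)cc(OC(C)=O)c(C=O)c1O[Si](C)(C)C(C)(C)C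
F6 | step 7 | 3-allyl-2-(tert-butyldimethylsilyloxy)-6-hydroxy-4-{2-[4-(triisopropylsilyloxy)phenyl]ethyl}benzaldehyde | C=CCc1c(CCc2ccc(O[Si](C(C)C)(C(C)C)C(C)C)cc2)cc(O)c(C=O)c1O[Si](C)(C)C(C)(C)C
F7 | step 4 | 2,6-bis(triisopropylsilyloxy)-4-{2-[4-(triisopropylsilyloxy)phenyl]ethyl}benzaldehyde | O=Cc1c(O[Si](C(C)C)(C(C)C)C(C)C)cc(CCc2ccc(O[Si](C(C)C)(C(C)C)C(C)C)cc2)cc1O[Si](C(C)C)(C(C)C)C(C)C
F8 | step 4 | 2,6-dihydroxy-4-{2-[4-(triisopropylsilyloxy)phenyl]ethyl}benzaldehyde | O=Cc1c(O)cc(CCc2ccc(O[Si](C(C)C)(C(C)C)C(C)C)cc2)cc1O
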